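**Retrosynthetic overview**
1. Ring numbering used here: C1 = tertiary carbinol carbon carrying CH2OBz; C2 and C3 = the cis acetoxy carbons; C4=C5 = ring alkene; C6 = free secondary carbinol. O2, O3, O6 and the CH2OBz carbon lie on one face, O1 on the other.
2. Endgame: removal of a silyl group from O6 and acetylation of O2 lead back to a cyclohexenol whose ring, C2 hydroxyl and C3 acetate are all made in one flask.
3. Key disconnection: C2–C3 by indium Barbier γ-acetoxyallylation of an acyclic α-hydroxy aldehyde, and C4=C5 by ring-closing metathesis of the resulting 1,7-diene. The carbocycle is the only ring of the target and is closed last, in this step.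
4. Enabling feature: the C4=C5 alkene lies between two oxygen-bearing allylic carbons (C3 and C6), and C3 belongs to the cis C2/C3 diol next to the tertiary carbinol C1. This is an alk-1-ene-3,4-diol unit on an α-hydroxy carbon, the direct output of a chelation-controlled acyloxyallylation, and C4 and C5 are the two ends of a metathesis closure.
5. The aldehyde (C1 and C6 already set) comes from a racemic bis-allylic alcohol by Sharpless kinetic-resolution epoxidation (a temporary oxirane, formed first), benzoate opening at the oxirane CH2 (gives CH2OBz and C1–OH), PMB removal and oxidation. The alcohol comes from 2,3-dibromopropene, 4-methoxybenzyl alcohol and acrolein.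

Key step: step 9

Remark on the chemistry: 3-bromopropenyl acetate is used as the E/Z mixture from its preparation, on the assumption that the derived allylindium species equilibrates before it adds.

Step 1
Reactants: 1 2,3-dibromoprop-1-ene; 2 4-methoxybenzyl alcohol
Product: 3 1-{[(2-bromoprop-2-en-1-yl)oxy]methyl}-4-methoxybenzene (2-bromoallyl PMB ether)
Conditions: 50% aq. NaOH, Bu4NHSO4 (cat.), toluene, rt
Reagents that add atoms: none
Why: Williamson etherification under phase transfer should occur only at the allylic CH2Br, because the vinylic bromide is inert to SN2; no stereocenter is formed.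

Step 2
Reactants: 3 2-bromoallyl PMB ether; 4 acrolein
Product: 6 rac-2-{[(4-methoxybenzyl)oxy]methyl}penta-1,4-dien-3-ol, via 2-lithioallyl PMB ether 5 (not isolated)
Conditions: t-BuLi (2 equiv), Et2O, −78 °C; then acrolein, −78 °C; then H2O
Reagents that add atoms: none
Why: Bromine–lithium exchange gives the vinyllithium, which at −78 °C should add 1,2 to acrolein faster than it loses alkoxide, giving the racemic bis-allylic alcohol (organolithium 1,2-addition to an enal).

Step 3
Reactants: 6 rac-2-{[(4-methoxybenzyl)oxy]methyl}penta-1,4-dien-3-ol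
Product: 7 (1S)-1-[(2S)-2-{[(4-methoxybenzyl)oxy]methyl}oxiran-2-yl]prop-2-en-1-ol
Conditions: Ti(OiPr)4 (10 mol%), L-(+)-diisopropyl tartrate (12 mol%), t-BuOOH (0.55 equiv), 4 Å MS, CH2Cl2, −20 °C; chromatographic removal of unreacted (R)-6
Reagents that add atoms: tert-butyl hydroperoxide, CC(C)(C)OO
Why: Sharpless asymmetric epoxidation run as a kinetic resolution: with L-(+)-tartrate the (S)-alcohol is the fast enantiomer and should be epoxidised on its matched, more nucleophilic 1,1-disubstituted alkene to the erythro epoxy alcohol, which fixes C6 by selection and the quaternary C1 by the reagent-controlled face, while the (R)-alcohol, whose only matched alkene is the slow vinyl group, stays behind (at most half of the racemate can be used).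

Step 4
Reactants: 7 epoxy alcohol
Product: 8 tert-butyl({(1S)-1-[(2S)-2-{[(4-methoxybenzyl)oxy]methyl}oxiran-2-yl]prop-2-en-1-yl}oxy)dimethylsilane
Conditions: TBSCl, imidazole, DMF, rt
Reagents that add atoms: tert-butyldimethylsilyl chloride, CC(C)(C)[Si](C)(C)Cl
Why: Silyl ether formation at the only free hydroxyl blocks O6 for the later acetylation and removes the alkoxide that could cause Payne-type oxirane migration in step 5.

Step 5
Reactants: 8 silylated epoxide; 9 benzoic acid
Product: 10 (2R,3S)-3-[(tert-butyldimethylsilyl)oxy]-2-hydroxy-2-{[(4-methoxybenzyl)oxy]methyl}pent-4-en-1-yl benzoate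
Conditions: PhCO2H (2 equiv), Cs2CO3 (0.2 equiv), DMF, 80 °C
Reagents that add atoms: none
Why: Carboxylate SN2 opening of a 2,2-disubstituted oxirane should occur at the unsubstituted CH2, so the C–O bond at the quaternary carbon is untouched (C1 retained) and the primary benzoate and free tertiary carbinol of the target appear together.

Step 6
Reactants: 10 PMB ether
Product: 11 (2R,3S)-3-[(tert-butyldimethylsilyl)oxy]-2-hydroxy-2-(hydroxymethyl)pent-4-en-1-yl benzoate
Conditions: DDQ, CH2Cl2/pH 7 phosphate buffer (10:1), 0 °C to rt
Reagents that add atoms: none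
Why: Oxidative PMB ether cleavage is neutral, so the silyl ether should survive and the benzoate should not migrate between the two CH2O arms (a migration would invert C1).

Step 7
Reactants: 11 diol
Product: 12 (2R,3S)-3-[(tert-butyldimethylsilyl)oxy]-2-formyl-2-hydroxypent-4-en-1-yl benzoate
Conditions: IBX, DMSO, rt; used directly
Reagents that add atoms: none
Why: IBX oxidation should convert the primary alcohol of the 1,2-diol into the aldehyde without glycol cleavage and leave the tertiary hydroxyl alone; the aldehyde has no α-hydrogen, so C1 cannot epimerise.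

Step 8
Reactants: 4 acrolein; 13 acetyl bromide
Product: 14 3-bromoprop-1-en-1-yl acetate (E/Z mixture)
Conditions: ZnCl2 (cat.), CH2Cl2, −20 °C to rt; distillation
Reagents that add atoms: none
Why: Acyl bromides add to acrolein in a conjugate sense (bromide to C3, acyl group to oxygen), a known route to 3-bromopropenyl esters.

Step 9
Reactants: 12 α-hydroxy aldehyde; 14 3-bromoprop-1-en-1-yl acetate
Product: 17 [(1S,2R,3R,6S)-3-acetoxy-6-[(tert-butyldimethylsilyl)oxy]-1,2-dihydroxycyclohex-4-en-1-yl]methyl benzoate, via acetoxyallylindium dibromide 15 (not isolated), via acyclic 1,7-diene 16 (not isolated)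
Conditions: In powder (2 equiv), THF/H2O (4:1), rt, until 14 is consumed; then CH2Cl2 (high dilution), second-generation Hoveyda–Grubbs catalyst (5–10 mol%), 40 °C, same flask
Reagents that add atoms: none
Why: Indium inserts into the allylic C–Br bond of 14 to give allylindium 15, which adds through its acetoxy-bearing γ-carbon to the aldehyde of 12 (C2–C3 bond) to give diene 16, and the ruthenium alkylidene then joins the two vinyl termini of 16 by a [2+2]/retro-[2+2] sequence that forms C4=C5 and releases ethylene. The closest known reaction types are the indium-mediated chain elongation of unprotected aldoses with 3-bromopropenyl esters and the Barbier allylation then metathesis route from ω-unsaturated sugar aldehydes to conduritol-type cyclohexenes, here run in one flask. The six-membered carbocycle, the only ring, is closed by ring-closing metathesis between two monosubstituted alkenes, which can only give the endocyclic cis alkene. C2 is set by substrate control: indium bridges the aldehyde oxygen and the free tertiary C1–OH in a five-membered chelate, and the allyl group should enter on the CH2OBz face, anti to the bulky CH(OTBS)CH=CH2 branch, which places O2 trans to O1. C3 is set by the relative topicity of this chelated closed transition state, which for 3-bromopropenyl esters and α-hydroxy aldehydes is expected to give the erythro C2/C3 pair (the cis diol on the ring), with the C3 acetate of the target delivered by the reagent. The step needs chelation rather than Felkin-type addition, secured by leaving O1 free and silylating O6, and a clean ring closure, secured because only the six-membered ring is accessible; acetyl migration between O3 and O2 does not matter because both become acetates in step 10.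

Step 10
Reactants: 17 cyclohexene monoacetate
Product: 18 [(1S,2R,3R,6S)-2,3-diacetoxy-6-[(tert-butyldimethylsilyl)oxy]-1-hydroxycyclohex-4-en-1-yl]methyl benzoate
Conditions: Ac2O, pyridine, DMAP (cat.), CH2Cl2, 0 °C
Reagents that add atoms: acetic anhydride, CC(=O)OC(C)=O
Why: Acetylation should take the remaining secondary hydroxyl while the hindered tertiary C1–OH stays free at 0 °C, and any regioisomeric monoacetate converges on the same diacetate.

Step 11
Reactants: 18 silyl ether
Product: 19 [(1R,2R,3R,6S)-2,3-diacetoxy-1,6-dihydroxycyclohex-4-en-1-yl]methyl benzoate (target)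
Conditions: HF·pyridine, THF/pyridine, 0 °C to rt
Reagents that add atoms: none
Why: Fluoride desilylation under acidic conditions should free O6 without the base-promoted 1,3-acyl migration from O2 or from the benzoate to the new hydroxyl.

**Compound list**
1 | 2,3-dibromoprop-1-ene | C=C(Br)CBr | starting material
2 | 4-methoxybenzyl alcohol | COc1ccc(CO)cc1 | starting material
3 | 1-{[(2-bromoprop-2-en-1-yl)oxy]methyl}-4-methoxybenzene | C=C(Br)COCc1ccc(OC)cc1 | intermediate
4 | acrolein | C=CC=O | starting material
5 | 2-lithio-3-[(4-methoxybenzyl)oxy]prop-1-ene | [Li]C(=C)COCc1ccc(OC)cc1 | intermediate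
6 | rac-2-{[(4-methoxybenzyl)oxy]methyl}penta-1,4-dien-3-ol | C=CC(O)C(=C)COCc1ccc(OC)cc1 | intermediate
7 | (1S)-1-[(2S)-2-{[(4-methoxybenzyl)oxy]methyl}oxiran-2-yl]prop-2-en-1-ol | C=C[C@H](O)[C@@]1(COCc2ccc(OC)cc2)CO1 | intermediate
8 | tert-butyl({(1S)-1-[(2S)-2-{[(4-methoxybenzyl)oxy]methyl}oxiran-2-yl]prop-2-en-1-yl}oxy)dimethylsilane | C=C[C@H](O[Si](C)(C)C(C)(C)C)[C@@]1(COCc2ccc(OC)cc2)CO1 | intermediate
9 | benzoic acid | OC(=O)c1ccccc1 | starting material
10 | (2R,3S)-3-[(tert-butyldimethylsilyl)oxy]-2-hydroxy-2-{[(4-methoxybenzyl)oxy]methyl}pent-4-en-1-yl benzoate | C=C[C@H](O[Si](C)(C)C(C)(C)C)[C@](O)(COC(=O)c1ccccc1)COCc1ccc(OC)cc1 | intermediate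
11 | (2R,3S)-3-[(tert-butyldimethylsilyl)oxy]-2-hydroxy-2-(hydroxymethyl)pent-4-en-1-yl benzoate | C=C[C@H](O[Si](C)(C)C(C)(C)C)[C@](O)(COC(=O)c1ccccc1)CO | intermediate
12 | (2R,3S)-3-[(tert-butyldimethylsilyl)oxy]-2-formyl-2-hydroxypent-4-en-1-yl benzoate | C=C[C@H](O[Si](C)(C)C(C)(C)C)[C@](O)(COC(=O)c1ccccc1)C=O | intermediate
13 | acetyl bromide | CC(=O)Br | starting material
14 | 3-bromoprop-1-en-1-yl acetate (E/Z mixture) | CC(=O)OC=CCBr | intermediate
15 | 3-acetoxyprop-2-en-1-ylindium dibromide (simplified monomeric formula of the allylindium reagent) | CC(=O)OC=CC[In](Br)Br | intermediate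
16 | (2S,3S)-2-[(1R,2R)-2-acetoxy-1-hydroxybut-3-en-1-yl]-3-[(tert-butyldimethylsilyl)oxy]-2-hydroxypent-4-en-1-yl benzoate | C=C[C@H](O[Si](C)(C)C(C)(C)C)[C@](O)(COC(=O)c1ccccc1)[C@H](O)[C@H](OC(C)=O)C=C | intermediate
17 | [(1S,2R,3R,6S)-3-acetoxy-6-[(tert-butyldimethylsilyl)oxy]-1,2-dihydroxycyclohex-4-en-1-yl]methyl benzoate | O[C@@H]1[C@H](OC(C)=O)C=C[C@H](O[Si](C)(C)C(C)(C)C)[C@]1(O)COC(=O)c1ccccc1 | intermediate
18 | [(1S,2R,3R,6S)-2,3-diacetoxy-6-[(tert-butyldimethylsilyl)oxy]-1-hydroxycyclohex-4-en-1-yl]methyl benzoate | CC(=O)O[C@@H]1[C@H](OC(C)=O)C=C[C@H](O[Si](C)(C)C(C)(C)C)[C@]1(O)COC(=O)c1ccccc1 | intermediate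
19 | [(1R,2R,3R,6S)-2,3-diacetoxy-1,6-dihydroxycyclohex-4-en-1-yl]methyl benzoate | CC(=O)O[C@@H]1[C@H](OC(C)=O)C=C[C@H](O)[C@]1(O)COC(=O)c1ccccc1 | target

Total step count: 11. Longest linear sequence: 10 steps (steps 1–7 and 9–11); step 8 is a one-step branch.

**Steps most likely to fail**

Step 9. The addition may go through a non-chelated conformer and lose facial selectivity at C2, the erythro C2/C3 preference may erode, or residual organoindium and allylic bromide may deactivate the ruthenium alkylidene in the one-flask protocol. The fallback sets out from 12 and comes back at 18, and it separates the two bond formations and uses a geometry-defined boron reagent. Aldehyde 12 is treated with the diisopropyl tartrate ester of (E)-3-(triethylsilyloxy)allylboronic acid (tartrate enantiomer matched to the substrate; toluene, 4 Å MS, −78 °C to rt). The E geometry and the closed chair transition state should enforce the anti C2/C3 pair and give (2S,3S)-3-[(tert-butyldimethylsilyl)oxy]-2-hydroxy-2-{(1R,2R)-1-hydroxy-2-[(triethylsilyl)oxy]but-3-en-1-yl}pent-4-en-1-yl benzoate F1. Ring-closing metathesis of the purified diene (second-generation Grubbs catalyst, CH2Cl2, 40 °C) should give [(1S,2R,3R,6S)-6-[(tert-butyldimethylsilyl)oxy]-1,2-dihydroxy-3-[(triethylsilyl)oxy]cyclohex-4-en-1-yl]methyl benzoate F2. Selective cleavage of the triethylsilyl ether (PPTS, MeOH, 0 °C) should give [(1S,2R,3R,6S)-6-[(tert-butyldimethylsilyl)oxy]-1,2,3-trihydroxycyclohex-4-en-1-yl]methyl benzoate F3, and acetylation of its two secondary hydroxyls (Ac2O, pyridine, DMAP, 0 °C) gives 18.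

Step 3. The rate difference between the two enantiomers, or between the two allylic alkenes, may be too small; competing epoxidation of the vinyl group would lower ee and diastereomeric purity. The fallback sets out from 6 and comes back at 7, and it separates resolution from epoxidation. Lipase acylation (Novozym 435, vinyl acetate, MTBE, rt) should acylate the (R)-alcohol to (3R)-2-{[(4-methoxybenzyl)oxy]methyl}penta-1,4-dien-3-yl acetate F5 and leave (3S)-2-{[(4-methoxybenzyl)oxy]methyl}penta-1,4-dien-3-ol F4. Hydroxyl-directed epoxidation of the resolved alcohol (VO(acac)2 cat., t-BuOOH, CH2Cl2, 0 °C) is erythro-selective for allylic alcohols with a substituent geminal to the carbinol and favours the more substituted alkene, and should give 7.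

Step 5. SN2 attack at the neopentyl-type oxirane CH2 may be slow, and opening at the quaternary carbon or silyl migration may compete at 80 °C. The fallback sets out from 7 and comes back at 10, and it reverses the order of protection and opening. The free epoxy alcohol 7 is opened with PhCO2H and Ti(OiPr)4 (CH2Cl2, rt), where chelation of titanium by the carbinol and oxirane oxygens directs benzoate to the distal CH2, to give (2R,3S)-2,3-dihydroxy-2-{[(4-methoxybenzyl)oxy]methyl}pent-4-en-1-yl benzoate F6. Selective silylation of its secondary hydroxyl (TBSOTf, 2,6-lutidine, CH2Cl2, −78 °C) gives 10.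

**Further compounds**
F1 | step 9 | (2S,3S)-3-[(tert-butyldimethylsilyl)oxy]-2-hydroxy-2-{(1R,2R)-1-hydroxy-2-[(triethylsilyl)oxy]but-3-en-1-yl}pent-4-en-1-yl benzoate | C=C[C@H](O[Si](C)(C)C(C)(C)C)[C@](O)(COC(=O)c1ccccc1)[C@H](O)[C@H](O[Si](CC)(CC)CC)C=C
F2 | step 9 | [(1S,2R,3R,6S)-6-[(tert-butyldimethylsilyl)oxy]-1,2-dihydroxy-3-[(triethylsilyl)oxy]cyclohex-4-en-1-yl]methyl benzoate | O[C@@H]1[C@H](O[Si](CC)(CC)CC)C=C[C@H](O[Si](C)(C)C(C)(C)C)[C@]1(O)COC(=O)c1ccccc1
F3 | step 9 | [(1S,2R,3R,6S)-6-[(tert-butyldimethylsilyl)oxy]-1,2,3-trihydroxycyclohex-4-en-1-yl]methyl benzoate | O[C@@H]1[C@H](O)C=C[C@H](O[Si](C)(C)C(C)(C)C)[C@]1(O)COC(=O)c1ccccc1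
F4 | step 3 | (3S)-2-{[(4-methoxybenzyl)oxy]methyl}penta-1,4-dien-3-ol | C=C[C@H](O)C(=C)COCc1ccc(OC)cc1
F5 | step 3 | (3R)-2-{[(4-methoxybenzyl)oxy]methyl}penta-1,4-dien-3-yl acetate | C=C[C@@H](OC(C)=O)C(=C)COCc1ccc(OC)cc1
F6 | step 5 | (2R,3S)-2,3-dihydroxy-2-{[(4-methoxybenzyl)oxy]methyl}pent-4-en-1-yl benzoate | C=C[C@H](O)[C@](O)(COC(=O)c1ccccc1)COCc1ccc(OC)cc1
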